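I charged the same amount of substrate into three flasks that differed in temperature, and I wanted the amount of target in each at one reading time.

all flasks: substrate 0.30 M; time 15 s

| charge | temperature |
|---|---|
| Monday's | 15 °C |
| Friday's | 55 °C |
| Thursday's | 35 °C |

    substrate ⇌ other conformer (K1 = 0.70, k1 = 0.044 s⁻¹, Ea1 = 76.0 kJ mol⁻¹, ΔH1 = 7.00 kJ mol⁻¹)
    substrate → target (k2 = 0.22 s⁻¹, Ea2 = 76.0 kJ mol⁻¹)
    other conformer → isomer of the product (k3 = 5.5 s⁻¹, Ea3 = 61.0 kJ mol⁻¹)
    target ⇌ isomer of the product (K4 = 0.35, k4 = 0.013 s⁻¹, Ea4 = 95.0 kJ mol⁻¹, ΔH4 = −11.0 kJ mol⁻¹)
    2 substrate → homo dimer (k5 = 0.052 M⁻¹ s⁻¹, Ea5 = 65.0 kJ mol⁻¹)
    target → over-reaction product (k6 = 0.029 s⁻¹, Ea6 = 74.0 kJ mol⁻¹)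
    (constants at 35 °C)

1. which flask leads in amount of target, in percent of the substrate charged ("all alike" within 1.5 percentage points) (Monday's / Friday's / Thursday's / all alike)
2. how much target is there at the end, in percent of the substrate charged: Monday's
3. how much target is there at the end, in percent of the substrate charged: Friday's
4. how much target is there at the end, in percent of the substrate charged: Thursday's

- percentages count the substrate that a species holds: one homo dimer counts as two
- where a step has two of a species, its rate is k times that concentration squared, and two are used at each turn
- at 35 °C the constants are as listed, elsewhere as the activation energies and enthalpies make them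
- in a conversion other conformer counts as not yet reacted

1. I followed Thursday's flask first, since the constants stand at its temperature. In the first instants of Thursday's flask substrate left towards target at 0.22 s⁻¹ and towards other conformer at 0.044 s⁻¹, the former faster by a factor of 5.0 at the start, counting the forward rate of the reversible step alone. Together these gave a loss rate of 0.264 s⁻¹, a lifetime of 3.79 s. In Thursday's flask I reckoned a lifetime of 0.180 s for other conformer, far shorter than the substrate's lifetime, so I treated it as a quasi-steady trace, with the step into it, at 0.044 s⁻¹ against 5.5 s⁻¹ out of it, as the rate-limiting step of the way to the isomer. In Thursday's flask the dimer step began at 0.0312 s⁻¹, less than that loss rate, and it weakens as substrate falls, so I set it aside in this estimate.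

2. In the middle of Thursday's run, as I reckoned it, target was fed at the substrate's pace and lost towards isomer and over-reaction product at 0.0420 s⁻¹, a lifetime of 23.8 s, longer than the substrate's. These are two first-order lags in series, so in Thursday's flask I expected target to rise, stop and fall. I carried one quantity, the peak time, the moment at which making and losing of target balance, ln(a/b)/(a − b), with a the substrate's loss rate and b the target's: 8.28 s. I counted no return from the isomer.

3. At the end, Thursday's reading at 15 s came later than the peak, by 0.282 of a target lifetime.

4. The step to target speeds up by a factor of 48 from the coldest to the hottest flask, so I took its square root, 6.91, as a rough stretch of both lifetimes each way from Thursday's. I put Monday's peak at about 57.2 s, so by this estimate Monday's reading came before it, at 0.573 of a substrate lifetime. I put Friday's peak at about 1.20 s, so by this estimate Friday's reading came 4.01 target lifetimes after it. I expected Thursday's flask to lead, and my reckoning gave that lead without amounts.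

5. The forecast named Thursday's, with 30.9% for Monday's, 11.5% for Friday's and 53.6% for Thursday's, and its reckoning began from the view that “the other conformer sits at steady state and drains to the isomer”.

The simulation put Thursday's ahead, with 30.9% in Monday's, 11.5% in Friday's and 53.7% in Thursday's. In Thursday's flask, each step taken net, target was made 8.59 times faster than it was used up at 2.46 s, but at 15.0 s it was made slower than it was used up, at a ratio of 0.237, and my peak time of 8.28 s lies between those two moments. The neighbouring flask is Thursday's read at 10 s, with the temperature and amounts unchanged, so my reckoned peak time stays the same and the reading falls 1.72 s past it instead of 6.72 s. That neighbouring flask held 58.5% of target, more than the 53.7% of Thursday's at 15 s, with 6.46% of substrate still there.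

The numbers of this flask were drawn at random within sensible limits; what happens was integrated by code.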